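(All runs come from a simulation with made-up constants; noise was put on by code.)

At early times in the earlier runs the substrate was already off the scale of the readings: at 0.200 min in the summer run substrate read 0.1 % and target 3.8 %, so 96.1 % of the charge stood in an unread pool, and I had to reckon how fast that pool clears into target.

| flask | substrate | reagent | temperature | remark | time |
|---|---|---|---|---|---|
| midnight | 27 mM | 14 mM | 105 °C | run made earlier |  |
| noon | 27 mM | 33 mM | 116 °C | run made earlier |  |
| summer | 27 mM | 55 mM | 105 °C | run made earlier |  |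
| east | 27 mM | 18.9 mM | 110 °C |  | 5.0 min |
| south-east | 27 mM | 60.0 mM | 110 °C |  | 15 min |

| run | time / min | target / % | substrate / % |
|---|---|---|---|
| midnight | 0.500 | 14.9 | 0 |
| midnight | 1.00 | 31.4 | 0 |
| midnight | 1.50 | 44.8 | 0 |
| midnight | 2.00 | 55.0 | 0 |
| midnight | 2.50 | 63.0 | 0.1 |
| noon | 0.200 | 16.6 | 0 |
| noon | 0.667 | 50.1 | 0 |
| noon | 1.33 | 71.9 | 0.2 |
| noon | 2.00 | 82.8 | 0.1 |
| noon | 2.50 | 86.2 | 0.4 |
| summer | 0.200 | 3.8 | 0.1 |
| summer | 0.417 | 10.9 | 0 |
| summer | 0.667 | 17.9 | 0.5 |
| summer | 1.33 | 32.4 | 0 |
| summer | 2.50 | 51.7 | 0.1 |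

(scatter of a reading: 0.3 percentage points)

* the flask that ends with the higher amount of target, in percent of the substrate charged, or "neither" when 2 percentage points or less lies between them (east / south-east / neither)
* final target, as a percentage of the substrate charged, in east
* final target, as a percentage of the substrate charged, in south-east



The first rung of my ladder was the substrate, which read 0 % at the first midnight reading, 0.500 min. The next was the clearing of the pool, for which I took the clearing constant k, a pseudo-first-order constant: the natural logarithm of the fraction of the charge not yet target, taken positive and divided by the time, assuming the whole pool ends as target. The last midnight reading gave 0.398 min⁻¹, and putting that back foretold 45.0 % at 1.50 min against the 44.8 % read, so I assumed no plateau below the full charge.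

The summer run, at the same 105 °C but with 55 mM of reagent against 14 mM, gave a lower 0.291 min⁻¹, and I drew a straight line through the clearing times, 2.51 min and 3.44 min, against c(reagent). The noon run's last reading gave 0.792 min⁻¹ at 116 °C, where the line at 105 °C gives 0.340 min⁻¹; 110 °C lies about half of the way from 105 °C to 116 °C, so I took the square root of that ratio, 1.53, as the factor up to 110 °C.

The top rung was the asked time. East got 0.582 min⁻¹, so 2.91 clearing times and 94.5 %. South-east clears more slowly at 0.430 min⁻¹, but its 15 min holds 6.45 clearing times, so I reckoned 99.8 %, higher than east by 5.3 percentage points.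

The forecast differed from my reckoning: it named east, with 88 % in east and 83 % in south-east, and judged that “Noon looks like a true plateau rather than clear target decay”.

The simulation named south-east, with 93.2 % in east and 98.6 % in south-east.

    substrate → intermediate B (k = 0.0700 s⁻¹, Ea = 88.0 kJ mol⁻¹)
    intermediate B → target (k = 0.0640 s⁻¹, Ea = 92.0 kJ mol⁻¹)
    reagent + intermediate B ⇌ intermediate C (K = 100 M⁻¹, k = 0.780 M⁻¹ s⁻¹, Ea = 71.0 kJ mol⁻¹, ΔH = 5.00 kJ mol⁻¹)
    substrate → intermediate A (k = 0.980 s⁻¹, Ea = 101 kJ mol⁻¹)
    substrate + target → side product (k = 0.160 M⁻¹ s⁻¹, Ea = 75.0 kJ mol⁻¹)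
    intermediate B ⇌ intermediate A (K = 1.70, k = 0.0440 s⁻¹, Ea = 106 kJ mol⁻¹, ΔH = −29.0 kJ mol⁻¹)
    (constants at 110 °C)

Read back from those ends, k was 0.538 min⁻¹ in east against my 0.582 min⁻¹, and 0.285 min⁻¹ in south-east against my 0.430 min⁻¹. For the neighbouring flask, east with 76 mM of reagent, the same line through 0.398 min⁻¹ and 0.291 min⁻¹, with the same factor, gave 0.391 min⁻¹, hence 85.8 % at 5.0 min. That flask gave 79.4 %, with 16.7 % still standing as intermediate C.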